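**Plan**

1. Locants follow the geranylgeranyl chain: C1 = ArCH2; C2=C3 = ring alkene; C6 = ring CHBr; C7 = ring quaternary carbon; C10 = chain CHBr; C11 = C(CH3)OH; C12, C13 = CH2; C14 = lactone CH–O; C15 = isopropenyl carbon.
2. Cuts: first C13–C14 of the 15-membered lactone, giving an (E)-3-chloro-2-methylprop-1-enyl benzoate (from the acid and methacrolein) that carries a vinyl group on C11. Then the C11 vinyl and C10 bromide go back to a Sharpless epoxy alcohol grown from an allyl group on C7. Last, the ArCH2–C2 bond (Negishi) leads to a benzylzinc and an enol triflate derived from 2-allyl-2-methylcyclohexane-1,3-dione.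
3. Forward: the six-membered carbocycle comes from the dione (desymmetrised, brominated, methylated, triflated), the arene is attached, the C8–C13 chain is grown on the allyl group, and the macrolactone is closed last by C–C bond formation.
4. Enabling feature: C14 is an allylic CH bearing both the lactone oxygen and the isopropenyl group, O–CH–C(CH3)=CH2. This is the SN2' image of an enol ester O–CH=C(CH3)–CH2Cl. C13 is the terminal carbon of a vinyl group on carbinol C11 and becomes nucleophilic on hydroboration.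
5. Stereochemistry: C7 and C6 from a CBS desymmetrisation followed by invertive Appel bromination; C11 and C10 from a Sharpless epoxidation followed by invertive bromide opening; C14 from the chiral copper catalyst in the ring closure.

Key step: step 19

Remark: the E isomer of the enol ester made in step 18 is taken forward, and the sense of induction of the copper ligand is assigned by analogy; the antipodal ligand is equally available.

**Route**

Step 1
Reactants: 1 2-methylcyclohexane-1,3-dione; 2 allyl bromide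
Product: 3 2-allyl-2-methylcyclohexane-1,3-dione
Conditions: NaOH (1 M aq), rt
Reagents that add atoms: none
Why: C-allylation of the stabilised 1,3-dione enolate in water (allylic SN2) is the standard entry to this dione and creates the future C7 quaternary carbon as a prochiral centre.

Step 2
Reactants: 3 2-allyl-2-methylcyclohexane-1,3-dione
Product: 4 (2R,3R)-2-allyl-3-hydroxy-2-methylcyclohexan-1-one (OH cis to allyl)
Conditions: (S)-2-methyl-CBS-oxazaborolidine (20 mol %), catecholborane (1.0 equiv), toluene, −78 → −60 °C; aqueous work-up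
Reagents that add atoms: none
Why: Corey–Bakshi–Shibata desymmetrising reduction, in which the (S)-catalyst treats the quaternary carbon as the large group and should give the (R)-carbinol, while hydride arrives on the ring face opposite the allyl group, so that OH ends up cis to allyl and the quaternary centre is fixed in the same event.

Step 3
Reactants: 4 (2R,3R)-2-allyl-3-hydroxy-2-methylcyclohexan-1-one
Product: 5 (2S,3S)-2-allyl-3-bromo-2-methylcyclohexan-1-one (Br trans to allyl)
Conditions: CBr4, P(n-Oct)3, toluene, 0 → 70 °C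
Reagents that add atoms: carbon tetrabromide BrC(Br)(Br)Br
Why: Appel bromination with SN2 inversion at the neopentylic carbinol (a small electron-rich trialkylphosphine and heat are the conditions used for such hindered secondary alcohols) should turn the OH cis to allyl into the Br trans to allyl, the β-carbonyl disfavouring cationic 1,2-shifts and the quaternary α-carbon excluding elimination toward the ketone.

Step 4
Reactants: 5 (2S,3S)-2-allyl-3-bromo-2-methylcyclohexan-1-one
Product: 6 (2S,3S)-2-allyl-3-bromo-2,6-dimethylcyclohexan-1-one (C6 epimers)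
Conditions: LiN(i-Pr)2, THF, −78 °C; MeI, −78 → −40 °C
Reagents that add atoms: iodomethane CI
Why: kinetic enolate alkylation at the only enolisable α-position, which places the future C3 methyl group; the new stereocentre is erased in step 5.

Step 5
Reactants: 6 (2S,3S)-2-allyl-3-bromo-2,6-dimethylcyclohexan-1-one
Product: 7 (5S,6S)-6-allyl-5-bromo-2,6-dimethylcyclohex-1-en-1-yl trifluoromethanesulfonate
Conditions: KN(SiMe3)2, THF, −78 °C; PhNTf2, −78 → 0 °C
Reagents that add atoms: N-phenylbis(trifluoromethanesulfonimide) O=S(=O)(N(c1ccccc1)S(=O)(=O)C(F)(F)F)C(F)(F)F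
Why: O-sulfonylation of the only possible enolate gives the tetrasubstituted enol triflate, as is routine for 2,2,6-trisubstituted cyclohexanones.

Step 6
Reactants: 8 methyl 4-hydroxy-3-methylbenzoate
Product: 9 methyl 3-methyl-4-(triisopropylsilyloxy)benzoate
Conditions: i-Pr3SiCl, imidazole, DMF, rt
Reagents that add atoms: triisopropylsilyl chloride CC(C)[Si](Cl)(C(C)C)C(C)C
Why: phenol silylation; the TIPS ether should survive the organozinc, hydride and mild Lewis-acid steps and leaves with fluoride at the end.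

Step 7
Reactants: 9 methyl 3-methyl-4-(triisopropylsilyloxy)benzoate
Product: 10 methyl 3-(bromomethyl)-4-(triisopropylsilyloxy)benzoate
Conditions: NBS, AIBN (cat.), PhCF3, 80 °C
Reagents that add atoms: N-bromosuccinimide O=C1CCC(=O)N1Br
Why: Wohl–Ziegler benzylic bromination, radical conditions in a non-polar solvent favouring the benzylic position over the ester-deactivated ring.

Step 8
Reactants: 7 (5S,6S)-6-allyl-5-bromo-2,6-dimethylcyclohex-1-en-1-yl trifluoromethanesulfonate; 10 methyl 3-(bromomethyl)-4-(triisopropylsilyloxy)benzoate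
Product: 12 methyl 3-{[(5S,6S)-6-allyl-5-bromo-2,6-dimethylcyclohex-1-en-1-yl]methyl}-4-(triisopropylsilyloxy)benzoate, via benzylzinc bromide 11 (not isolated)
Conditions: 10, Zn dust, LiCl, THF, 0 °C → rt; then 7, Pd(OAc)2 (3 mol %), SPhos (6 mol %), THF, rt → 50 °C
Reagents that add atoms: none
Why: Negishi sp3–sp2 coupling, in which LiCl-assisted zinc insertion into the benzylic bromide tolerates the ester and zerovalent palladium adds to the vinyl triflate but not to the neopentylic secondary bromide.

Step 9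
Reactants: 12 methyl 3-{[(5S,6S)-6-allyl-5-bromo-2,6-dimethylcyclohex-1-en-1-yl]methyl}-4-(triisopropylsilyloxy)benzoate
Product: 14 methyl 3-{[(5S,6S)-5-bromo-6-(3-hydroxypropyl)-2,6-dimethylcyclohex-1-en-1-yl]methyl}-4-(triisopropylsilyloxy)benzoate, via B-alkyl-9-BBN adduct 13 (not isolated)
Conditions: 9-BBN, THF, 0 °C → rt; then H2O2 (30%), pH 7 phosphate buffer, 0 °C → rt
Reagents that add atoms: hydrogen peroxide OO
Why: hydroboration–oxidation, 9-BBN adding anti-Markovnikov to the monosubstituted allyl alkene only (the tetrasubstituted ring alkene and the ester are inert) and buffered peroxide sparing the aryl silyl ether.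

Step 10
Reactants: 14 methyl 3-{[(5S,6S)-5-bromo-6-(3-hydroxypropyl)-2,6-dimethylcyclohex-1-en-1-yl]methyl}-4-(triisopropylsilyloxy)benzoate; 15 2-(triphenylphosphoranylidene)propanal
Product: 17 methyl 3-{[(5S,6S)-5-bromo-2,6-dimethyl-6-[(3E)-4-methyl-5-oxopent-3-en-1-yl]cyclohex-1-en-1-yl]methyl}-4-(triisopropylsilyloxy)benzoate, via aldehyde 16 (not isolated)
Conditions: Dess–Martin periodinane, CH2Cl2, rt; filter, concentrate; then 15, toluene, 80 °C
Reagents that add atoms: none
Why: Dess–Martin oxidation followed by Wittig olefination with a stabilised formyl ylide, which should give the (E)-2-methyl enal under the usual thermodynamic control and reacts with the saturated aldehyde faster than with the conjugated product.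

Step 11
Reactants: 17 the (E)-enal from step 10
Product: 18 methyl 3-{[(5S,6S)-5-bromo-6-[(3E)-5-hydroxy-4-methylpent-3-en-1-yl]-2,6-dimethylcyclohex-1-en-1-yl]methyl}-4-(triisopropylsilyloxy)benzoate
Conditions: NaBH4, CeCl3·7H2O, MeOH, −40 → 0 °C
Reagents that add atoms: none
Why: Luche 1,2-reduction, chemoselective for the enal carbonyl over the benzoate ester and the alkyl bromide.

Step 12
Reactants: 18 the (E)-allylic alcohol from step 11
Product: 19 methyl 3-{[(5S,6S)-5-bromo-6-{2-[(2S,3S)-3-(hydroxymethyl)-3-methyloxiran-2-yl]ethyl}-2,6-dimethylcyclohex-1-en-1-yl]methyl}-4-(triisopropylsilyloxy)benzoate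
Conditions: Ti(Oi-Pr)4 (10 mol %), L-(+)-diethyl tartrate (12 mol %), t-BuOOH, 4 Å molecular sieves, CH2Cl2, −20 °C
Reagents that add atoms: tert-butyl hydroperoxide CC(C)(C)OO
Why: Sharpless asymmetric epoxidation, reagent control by L-(+)-tartrate giving the (2S,3S)-epoxy alcohol as for other (E)-2-methyl allylic alcohols, while the ring alkene, which has no directing hydroxyl, is left alone.

Step 13
Reactants: 19 the (2S,3S)-epoxy alcohol from step 12
Product: 20 methyl 3-{[(5S,6S)-5-bromo-6-[(3R,4S)-3-bromo-4,5-dihydroxy-4-methylpentyl]-2,6-dimethylcyclohex-1-en-1-yl]methyl}-4-(triisopropylsilyloxy)benzoate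
Conditions: Ti(Oi-Pr)4 (1.5 equiv), Et2NH·HBr, CH2Cl2, rt
Reagents that add atoms: diethylammonium bromide CC[NH2+]CC.[Br-]
Why: titanium-assisted regioselective opening of a 2,3-epoxy alcohol at the carbon remote from the hydroxymethyl group, bromide attacking the secondary carbon C10 with inversion (10R) while the fully substituted C11 keeps its oxygen (11S).

Step 14
Reactants: 20 the bromo diol from step 13
Product: 21 methyl 3-{[(5S,6S)-5-bromo-6-[(3R,4S)-3-bromo-4-methyl-4,5-bis(triethylsilyloxy)pentyl]-2,6-dimethylcyclohex-1-en-1-yl]methyl}-4-(triisopropylsilyloxy)benzoate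
Conditions: Et3SiOTf, 2,6-lutidine, CH2Cl2, −78 → 0 °C
Reagents that add atoms: triethylsilyl trifluoromethanesulfonate CC[Si](CC)(CC)OS(=O)(=O)C(F)(F)F
Why: silylation of both hydroxyls, the tertiary silyl ether blocking bromohydrin-to-epoxide closure in the basic Wittig step and protecting the tertiary alcohol during acyl chloride formation.

Step 15
Reactants: 21 the bis(triethylsilyl) ether from step 14
Product: 22 methyl 3-{[(5S,6S)-5-bromo-6-[(3R,4S)-3-bromo-4-methyl-5-oxo-4-(triethylsilyloxy)pentyl]-2,6-dimethylcyclohex-1-en-1-yl]methyl}-4-(triisopropylsilyloxy)benzoate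
Conditions: (COCl)2, DMSO, CH2Cl2, −78 → −40 °C; Et3N, −78 → 0 °C
Reagents that add atoms: none
Why: Swern oxidation, which converts a primary triethylsilyl ether directly into the aldehyde while the tertiary triethylsilyl and aryl triisopropylsilyl ethers persist.

Step 16
Reactants: 22 the α-silyloxy aldehyde from step 15
Product: 23 methyl 3-{[(5S,6S)-5-bromo-6-[(3R,4S)-3-bromo-4-methyl-4-(triethylsilyloxy)hex-5-en-1-yl]-2,6-dimethylcyclohex-1-en-1-yl]methyl}-4-(triisopropylsilyloxy)benzoate
Conditions: Ph3PCH3Br, KN(SiMe3)2, THF, 0 °C; then 22, −78 → 0 °C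
Reagents that add atoms: methyltriphenylphosphonium bromide C[P+](c1ccccc1)(c1ccccc1)c1ccccc1.[Br-]
Why: Wittig methylenation of an aldehyde that has no α-hydrogen (no epimerisation) and reacts with the ylide much faster than the aryl ester does, giving the C12=C13 vinyl group.

Step 17
Reactants: 23 the vinyl compound from step 16
Product: 24 3-{[(5S,6S)-5-bromo-6-[(3R,4S)-3-bromo-4-methyl-4-(triethylsilyloxy)hex-5-en-1-yl]-2,6-dimethylcyclohex-1-en-1-yl]methyl}-4-(triisopropylsilyloxy)benzoic acid
Conditions: Me3SnOH, 1,2-dichloroethane, 80 °C; dilute aq. HCl wash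
Reagents that add atoms: trimethyltin hydroxide C[Sn](C)(C)O
Why: trimethyltin hydroxide ester cleavage under near-neutral conditions should hydrolyse the methyl benzoate without touching the aryl silyl ether, the tertiary silyl ether or the bromides.

Step 18
Reactants: 24 the benzoic acid from step 17; 25 methacrolein
Product: 28 (1E)-3-chloro-2-methylprop-1-en-1-yl ester of acid 24, via acid chloride 26 (not isolated), via 1-chloro-2-methylallyl ester 27 (not isolated)
Conditions: 1-chloro-N,N,2-trimethylprop-1-en-1-amine, CH2Cl2, 0 °C → rt; then 25 (5 equiv), ZnCl2 (5 mol %), −20 → 0 °C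
Reagents that add atoms: 1-chloro-N,N,2-trimethylprop-1-en-1-amine CC(C)=C(Cl)N(C)C
Why: neutral acid chloride formation with an α-chloroenamine followed by Lewis-acid-catalysed addition of the acyl chloride across the enal carbonyl and allylic 1,3-chloride shift to the conjugated enol ester, the known route from acyl halides and acrolein to 3-halopropenyl esters, the E isomer being expected to predominate on equilibration and being separable.

Step 19
Reactants: 28 the (E)-3-chloro-2-methylprop-1-enyl ester from step 18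
Product: 31 bis-silyl macrolactone (the target skeleton with C11–OSiEt3 plus ArO–Si(i-Pr)3; 6S,7S,10R,11S,14S), via B-alkyl-9-BBN adduct 29 (not isolated), via potassium tert-butoxyborate 30 (not isolated)
Conditions: 9-BBN, THF, 0 °C → rt; KOt-Bu (1.0 equiv), −20 °C; slow addition to CuOTf·(toluene)0.5 (20 mol %), (R)-DTBM-SEGPHOS (22 mol %), THF/1,4-dioxane, 25 °C, ca. 1 mM
Reagents that add atoms: none
Why: Proposed new method: 9-BBN adds anti-Markovnikov to the C12=C13 vinyl group only, the tert-butoxide ate complex of the resulting primary borane transmetalates to the bisphosphine–copper catalyst, and the alkylcopper attacks the enol-ester carbon C14 anti to the allylic chloride (SN2' through a σ-allyl trivalent copper species that reductively eliminates before allyl isomerisation), so that C13–C14 forms and the double bond moves into the isopropenyl group. The closest known reaction types are the copper-catalysed γ-selective allyl–alkyl coupling of B-alkyl-9-BBN reagents with primary allylic chlorides and the copper-catalysed asymmetric SN2' alkylation of 3-bromopropenyl esters by alkyl Grignard reagents to give secondary allylic esters; their intramolecular union on an enol ester is the new element. The 15-membered lactone closes in a 15-exo-trig SN2' mode under syringe-pump pseudo-dilution. C14 is the new stereocentre and is controlled by the chiral ligand, which selects the enantiotopic face of the E enol ester, the existing centres at C6, C7, C10 and C11 being too remote to dominate. The step needs γ over α regioselectivity (inherent to the anti-SN2' pathway, and α attack would require a 17-membered ring holding an E alkene), ring closure over oligomerisation (slow addition), and chemoselectivity for the allylic chloride over the two hindered secondary alkyl bromides and the esters, which neutral alkylcopper and borate species should not attack at 25 °C.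

Step 20
Reactants: 31 bis-silyl macrolactone
Product: 32 CNP0305154.1 (target; 6S,7S,10R,11S,14S)
Conditions: Bu4NF, AcOH (1:1), THF, 0 °C → rt
Reagents that add atoms: none
Why: fluoride-mediated cleavage of the aryl triisopropylsilyl and tertiary triethylsilyl ethers, buffered with acetic acid so that the C10/C11 bromohydrin should not close to the epoxide and the lactone is not opened.

**Compound list**

1 | 2-methylcyclohexane-1,3-dione | CC1C(=O)CCCC1=O | starting material
2 | allyl bromide | C=CCBr | starting material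
3 | 2-allyl-2-methylcyclohexane-1,3-dione | C=CCC1(C)C(=O)CCCC1=O | intermediate
4 | (2R,3R)-2-allyl-3-hydroxy-2-methylcyclohexan-1-one | C=CC[C@@]1(C)C(=O)CCC[C@H]1O | intermediate
5 | (2S,3S)-2-allyl-3-bromo-2-methylcyclohexan-1-one | C=CC[C@@]1(C)C(=O)CCC[C@@H]1Br | intermediate
6 | (2S,3S)-2-allyl-3-bromo-2,6-dimethylcyclohexan-1-one (C6 epimers) | C=CC[C@@]1(C)C(=O)C(C)CC[C@@H]1Br | intermediate
7 | (5S,6S)-6-allyl-5-bromo-2,6-dimethylcyclohex-1-en-1-yl trifluoromethanesulfonate | C=CC[C@@]1(C)C(OS(=O)(=O)C(F)(F)F)=C(C)CC[C@@H]1Br | intermediate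
8 | methyl 4-hydroxy-3-methylbenzoate | COC(=O)c1ccc(O)c(C)c1 | starting material
9 | methyl 3-methyl-4-(triisopropylsilyloxy)benzoate | COC(=O)c1ccc(O[Si](C(C)C)(C(C)C)C(C)C)c(C)c1 | intermediate
10 | methyl 3-(bromomethyl)-4-(triisopropylsilyloxy)benzoate | COC(=O)c1ccc(O[Si](C(C)C)(C(C)C)C(C)C)c(CBr)c1 | intermediate
11 | [5-(methoxycarbonyl)-2-(triisopropylsilyloxy)benzyl]zinc bromide | COC(=O)c1ccc(O[Si](C(C)C)(C(C)C)C(C)C)c(C[Zn]Br)c1 | intermediate
12 | methyl 3-{[(5S,6S)-6-allyl-5-bromo-2,6-dimethylcyclohex-1-en-1-yl]methyl}-4-(triisopropylsilyloxy)benzoate | C=CC[C@@]1(C)C(=C(C)CC[C@@H]1Br)Cc1cc(ccc1O[Si](C(C)C)(C(C)C)C(C)C)C(=O)OC | intermediate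
13 | B-alkyl-9-BBN adduct of 12 (boron on the terminal allyl carbon) | C1CC2CCCC(C1)B2CCC[C@@]3(C)C(=C(C)CC[C@@H]3Br)Cc3cc(ccc3O[Si](C(C)C)(C(C)C)C(C)C)C(=O)OC | intermediate
14 | methyl 3-{[(5S,6S)-5-bromo-6-(3-hydroxypropyl)-2,6-dimethylcyclohex-1-en-1-yl]methyl}-4-(triisopropylsilyloxy)benzoate | OCCC[C@@]1(C)C(=C(C)CC[C@@H]1Br)Cc1cc(ccc1O[Si](C(C)C)(C(C)C)C(C)C)C(=O)OC | intermediate
15 | 2-(triphenylphosphoranylidene)propanal | CC(C=O)=P(c1ccccc1)(c1ccccc1)c1ccccc1 | starting material
16 | methyl 3-{[(5S,6S)-5-bromo-2,6-dimethyl-6-(3-oxopropyl)cyclohex-1-en-1-yl]methyl}-4-(triisopropylsilyloxy)benzoate | O=CCC[C@@]1(C)C(=C(C)CC[C@@H]1Br)Cc1cc(ccc1O[Si](C(C)C)(C(C)C)C(C)C)C(=O)OC | intermediate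
17 | methyl 3-{[(5S,6S)-5-bromo-2,6-dimethyl-6-[(3E)-4-methyl-5-oxopent-3-en-1-yl]cyclohex-1-en-1-yl]methyl}-4-(triisopropylsilyloxy)benzoate | O=C/C(C)=C/CC[C@@]1(C)C(=C(C)CC[C@@H]1Br)Cc1cc(ccc1O[Si](C(C)C)(C(C)C)C(C)C)C(=O)OC | intermediate
18 | methyl 3-{[(5S,6S)-5-bromo-6-[(3E)-5-hydroxy-4-methylpent-3-en-1-yl]-2,6-dimethylcyclohex-1-en-1-yl]methyl}-4-(triisopropylsilyloxy)benzoate | OC/C(C)=C/CC[C@@]1(C)C(=C(C)CC[C@@H]1Br)Cc1cc(ccc1O[Si](C(C)C)(C(C)C)C(C)C)C(=O)OC | intermediate
19 | methyl 3-{[(5S,6S)-5-bromo-6-{2-[(2S,3S)-3-(hydroxymethyl)-3-methyloxiran-2-yl]ethyl}-2,6-dimethylcyclohex-1-en-1-yl]methyl}-4-(triisopropylsilyloxy)benzoate | OC[C@]1(C)O[C@H]1CC[C@@]2(C)C(=C(C)CC[C@@H]2Br)Cc2cc(ccc2O[Si](C(C)C)(C(C)C)C(C)C)C(=O)OC | intermediate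
20 | methyl 3-{[(5S,6S)-5-bromo-6-[(3R,4S)-3-bromo-4,5-dihydroxy-4-methylpentyl]-2,6-dimethylcyclohex-1-en-1-yl]methyl}-4-(triisopropylsilyloxy)benzoate | OC[C@](C)(O)[C@H](Br)CC[C@@]1(C)C(=C(C)CC[C@@H]1Br)Cc1cc(ccc1O[Si](C(C)C)(C(C)C)C(C)C)C(=O)OC | intermediate
21 | methyl 3-{[(5S,6S)-5-bromo-6-[(3R,4S)-3-bromo-4-methyl-4,5-bis(triethylsilyloxy)pentyl]-2,6-dimethylcyclohex-1-en-1-yl]methyl}-4-(triisopropylsilyloxy)benzoate | CC[Si](CC)(CC)OC[C@](C)(O[Si](CC)(CC)CC)[C@H](Br)CC[C@@]1(C)C(=C(C)CC[C@@H]1Br)Cc1cc(ccc1O[Si](C(C)C)(C(C)C)C(C)C)C(=O)OC | intermediate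
22 | methyl 3-{[(5S,6S)-5-bromo-6-[(3R,4S)-3-bromo-4-methyl-5-oxo-4-(triethylsilyloxy)pentyl]-2,6-dimethylcyclohex-1-en-1-yl]methyl}-4-(triisopropylsilyloxy)benzoate | O=C[C@](C)(O[Si](CC)(CC)CC)[C@H](Br)CC[C@@]1(C)C(=C(C)CC[C@@H]1Br)Cc1cc(ccc1O[Si](C(C)C)(C(C)C)C(C)C)C(=O)OC | intermediate
23 | methyl 3-{[(5S,6S)-5-bromo-6-[(3R,4S)-3-bromo-4-methyl-4-(triethylsilyloxy)hex-5-en-1-yl]-2,6-dimethylcyclohex-1-en-1-yl]methyl}-4-(triisopropylsilyloxy)benzoate | C=C[C@](C)(O[Si](CC)(CC)CC)[C@H](Br)CC[C@@]1(C)C(=C(C)CC[C@@H]1Br)Cc1cc(ccc1O[Si](C(C)C)(C(C)C)C(C)C)C(=O)OC | intermediate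
24 | 3-{[(5S,6S)-5-bromo-6-[(3R,4S)-3-bromo-4-methyl-4-(triethylsilyloxy)hex-5-en-1-yl]-2,6-dimethylcyclohex-1-en-1-yl]methyl}-4-(triisopropylsilyloxy)benzoic acid | C=C[C@](C)(O[Si](CC)(CC)CC)[C@H](Br)CC[C@@]1(C)C(=C(C)CC[C@@H]1Br)Cc1cc(ccc1O[Si](C(C)C)(C(C)C)C(C)C)C(=O)O | intermediate
25 | methacrolein | C=C(C)C=O | starting material
26 | acid chloride of 24 | C=C[C@](C)(O[Si](CC)(CC)CC)[C@H](Br)CC[C@@]1(C)C(=C(C)CC[C@@H]1Br)Cc1cc(ccc1O[Si](C(C)C)(C(C)C)C(C)C)C(=O)Cl | intermediate
27 | 1-chloro-2-methylallyl ester of 24 (both epimers at the chloro carbon) | C=C[C@](C)(O[Si](CC)(CC)CC)[C@H](Br)CC[C@@]1(C)C(=C(C)CC[C@@H]1Br)Cc1cc(ccc1O[Si](C(C)C)(C(C)C)C(C)C)C(=O)OC(Cl)C(C)=C | intermediate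
28 | (1E)-3-chloro-2-methylprop-1-en-1-yl ester of 24 | C=C[C@](C)(O[Si](CC)(CC)CC)[C@H](Br)CC[C@@]1(C)C(=C(C)CC[C@@H]1Br)Cc1cc(ccc1O[Si](C(C)C)(C(C)C)C(C)C)C(=O)O/C=C(\C)CCl | intermediate
29 | B-alkyl-9-BBN adduct of 28 (boron on C13) | C1CC2CCCC(C1)B2CC[C@](C)(O[Si](CC)(CC)CC)[C@H](Br)CC[C@@]3(C)C(=C(C)CC[C@@H]3Br)Cc3cc(ccc3O[Si](C(C)C)(C(C)C)C(C)C)C(=O)O/C=C(\C)CCl | intermediate
30 | potassium tert-butoxyborate of 29 | [K+].CC(C)(C)O[B-]1(C2CCCC1CCC2)CC[C@](C)(O[Si](CC)(CC)CC)[C@H](Br)CC[C@@]3(C)C(=C(C)CC[C@@H]3Br)Cc3cc(ccc3O[Si](C(C)C)(C(C)C)C(C)C)C(=O)O/C=C(\C)CCl | intermediate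
31 | bis-silyl macrolactone (15-membered lactone; C11–OSiEt3; ArO–Si(i-Pr)3; 6S,7S,10R,11S,14S) | C=C(C)[C@@H]1CC[C@](C)(O[Si](CC)(CC)CC)[C@H](Br)CC[C@@]2(C)C(=C(C)CC[C@@H]2Br)Cc2cc(ccc2O[Si](C(C)C)(C(C)C)C(C)C)C(=O)O1 | intermediate
32 | CNP0305154.1 (6S,7S,10R,11S,14S) | C=C(C)[C@@H]1CC[C@](C)(O)[C@H](Br)CC[C@@]2(C)C(=C(C)CC[C@@H]2Br)Cc2cc(ccc2O)C(=O)O1 | target

**Step count and risks**

Total step count: 20. Longest linear sequence: 18 steps (steps 1–5 and 8–20, from 2-methylcyclohexane-1,3-dione); steps 6–7 prepare the benzyl bromide in parallel.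

Steps most likely to fail:

1. Step 19 (proposed new method). The ate complex may transmetalate to copper more slowly than open-chain material couples with itself, giving oligomers. tert-Butoxide may instead transfer to the enol ester and cleave it, releasing methacrolein. The ligand may not impose sufficient facial control at C14. The fallback uses known chemistry, sets out from 23 and returns at 31; the ring is then closed at oxygen and the C13–C14 bond is made intermolecularly. Hydroboration of 23 with 9-BBN gives the B-alkyl-9-BBN adduct F1. In the same flask, carbonylative Suzuki–Miyaura coupling with 2-iodopropene (Pd(PPh3)4, K3PO4, CO 1 atm) gives the isopropenyl ketone F2. CBS reduction with the (R)-oxazaborolidine and catecholborane should set C14 in the (S)-allylic alcohol F3. Me3SnOH then cleaves the methyl ester to the seco acid F4, and Yamaguchi macrolactonisation (2,4,6-trichlorobenzoyl chloride, Et3N, then DMAP, toluene, high dilution) gives 31.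

2. Step 18. The tertiary allylic silyl ether may be cleaved or ionised by the acyl chloride and ZnCl2, the 1,3-chloride shift may stop short, or the enol ester may form as an inseparable E/Z mixture. The fallback avoids any acyl chloride, sets out from 23 and returns at 31. Linear hydroformylation of the vinyl group (Rh(acac)(CO)2, Xantphos, CO/H2) gives the aldehyde F5. A catalytic asymmetric Nozaki–Hiyama–Kishi addition of 2-bromopropene (CrCl2, NiCl2 cat., chiral sulfonamide ligand) then gives the (S)-allylic alcohol F3, which is hydrolysed to the seco acid F4 and lactonised to 31 as described for step 19.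

3. Step 3. SN2 displacement at the neopentylic carbinol is slow, so elimination to the cyclohexene or a 1,2-shift of a group from the quaternary carbon may compete, and incomplete inversion would erode the C6 configuration. The fallback sets out from 4 and returns at 5, separating activation from displacement. The alcohol is converted to the triflate F6 (Tf2O, pyridine, CH2Cl2, −30 °C), which is displaced by Bu4NBr in toluene at rt, so that a naked bromide meets a far better leaving group at low temperature.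

Further compounds

F1 | step 19 | B-alkyl-9-BBN adduct of 23 (boron on C13) | C1CC2CCCC(C1)B2CC[C@](C)(O[Si](CC)(CC)CC)[C@H](Br)CC[C@@]3(C)C(=C(C)CC[C@@H]3Br)Cc3cc(ccc3O[Si](C(C)C)(C(C)C)C(C)C)C(=O)OC
F2 | step 19 | isopropenyl ketone (C14 carbonyl) methyl ester | C=C(C)C(=O)CC[C@](C)(O[Si](CC)(CC)CC)[C@H](Br)CC[C@@]1(C)C(=C(C)CC[C@@H]1Br)Cc1cc(ccc1O[Si](C(C)C)(C(C)C)C(C)C)C(=O)OC
F3 | step 19 | (14S)-allylic alcohol methyl ester | C=C(C)[C@@H](O)CC[C@](C)(O[Si](CC)(CC)CC)[C@H](Br)CC[C@@]1(C)C(=C(C)CC[C@@H]1Br)Cc1cc(ccc1O[Si](C(C)C)(C(C)C)C(C)C)C(=O)OC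
F4 | step 19 | (14S)-seco acid | C=C(C)[C@@H](O)CC[C@](C)(O[Si](CC)(CC)CC)[C@H](Br)CC[C@@]1(C)C(=C(C)CC[C@@H]1Br)Cc1cc(ccc1O[Si](C(C)C)(C(C)C)C(C)C)C(=O)O
F5 | step 18 | C14 aldehyde methyl ester (hydroformylation product of 23) | O=CCC[C@](C)(O[Si](CC)(CC)CC)[C@H](Br)CC[C@@]1(C)C(=C(C)CC[C@@H]1Br)Cc1cc(ccc1O[Si](C(C)C)(C(C)C)C(C)C)C(=O)OC
F6 | step 3 | (1R,2R)-2-allyl-2-methyl-3-oxocyclohexyl trifluoromethanesulfonate | C=CC[C@@]1(C)C(=O)CCC[C@H]1OS(=O)(=O)C(F)(F)F
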